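**Assumptions (one line each)**
- The target SMILES contains no stereocentres. The CMe2 carbons are not stereogenic, so every compound below is achiral and "single enantiomer" is moot.
- The SMILES is taken literally: a 5,8-dihydroxy-6-(3-hydroxy-3-methylbutyl)isoflavone whose B ring is a 2'-hydroxy-4',5'-(2,2-dimethylpyrano) unit.
- 2,2-Dimethyloxetane is made in two steps from the commercial diol, because I could not assume it is purchasable.

## Retrosynthesis
1. The 5,8-hydroquinone is carried as the 5,8-dimethyl ether and unmasked at the end by CAN oxidation to the quinone, then dithionite reduction.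
2. The C3–C1' bond comes from a Suzuki coupling of a 3-iodochromone with a pre-built 6-boryl-7-OMOM-2,2-dimethylchromene. That chromene is made from resorcinol and prenal.
3. The A-ring pyranone forms last in the A fragment, from a 2'-hydroxyacetophenone via its enaminone and I2. The C6 chain is installed earlier on the acetophenone as an aryl iodide. This is the new step: Co/Ni arylative opening of 2,2-dimethyloxetane.
4. Ring order: the B-ring pyran forms first (separate fragment), then the A-ring pyranone, then the biaryl C3–C1' bond, then the quinone and hydroquinone.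

## Forward route

**Step 1**
- Reactants: 1 (2,5-dimethoxyphenol), 2 (MOMCl)
- Product: 3 (1-(methoxymethoxy)-2,5-dimethoxybenzene)
- Conditions: NaH, THF, 0 °C→rt
- Reagents that add atoms: MOMCl, ClCOC
- Why: Williamson-type O-alkylation installs a MOM group, which is a strong directing group for the next step.

**Step 2**
- Reactants: 3, 4 (N-methoxy-N-methylacetamide)
- Product: 5 (1-[2-(methoxymethoxy)-3,6-dimethoxyphenyl]ethan-1-one)
- Conditions: n-BuLi, THF, −78→−20 °C; then 4 (1.5 equiv), −78 °C→rt
- Reagents that add atoms: CC(=O)N(C)OC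
- Why: Directed ortho-metalation occurs at C6, which is flanked by OMOM and OMe (cooperative effect). The Weinreb amide then gives the ketone without over-addition.

**Step 3**
- Reactants: 5, 6 (N-iodosuccinimide)
- Product: 7 (1-[5-iodo-2-(methoxymethoxy)-3,6-dimethoxyphenyl]ethan-1-one)
- Conditions: NIS, MeCN, 40 °C
- Reagents that add atoms: NIS, O=C1CCC(=O)N1I
- Why: Electrophilic iodination goes to C5', which is para to OMOM and ortho to OMe; it is the only strongly activated free position.

**Step 4**
- Reactants: 8 (3-methylbutane-1,3-diol), 9 (TsCl)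
- Product: 10 (3-hydroxy-3-methylbutyl tosylate)
- Conditions: TsCl, pyridine, CH2Cl2, 0 °C
- Reagents that add atoms: TsCl, Cc1ccc(S(=O)(=O)Cl)cc1
- Why: The primary OH is tosylated selectively over the tertiary OH on steric grounds.

**Step 5**
- Reactant: 10
- Product: 11 (2,2-dimethyloxetane)
- Conditions: KOtBu, THF, 65 °C; product distilled out as a THF solution
- Reagents that add atoms: none
- Why: Intramolecular Williamson (4-exo-tet) closure by the tertiary alkoxide displacing the primary tosylate.

**Step 6 (key new step)**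
- Reactants: 7, 11
- Product: 12 (1-[5-(3-hydroxy-3-methylbutyl)-2-(methoxymethoxy)-3,6-dimethoxyphenyl]ethan-1-one)
- Conditions: 11 (3 equiv), vitamin B12 (10 mol%), NiBr2·glyme (10 mol%), dtbbpy (10 mol%), Zn (3 equiv), ZnBr2 (0.5 equiv), DMA, blue LEDs, 35 °C, 24 h, sealed tube; then 1 M HCl work-up
- Reagents that add atoms: 2,2-dimethyloxetane, CC1(C)CCO1
- Why: Proposed new method: Zn-reduced Co(I) (B12) opens the Zn2+-activated oxetane by SN2 at the unhindered C4 methylene, because the tertiary C2–O bond is shut to SN2. This gives a (3-oxido-3-methylbutyl)-Co(III) species, and light-driven Co–C homolysis releases the primary radical. That radical is captured by ArNi(II)I (from oxidative addition of 7), and C(sp2)–C(sp3) reductive elimination forms the C6–CH2 bond and the tertiary alkoxide in one step. The closest known reactions are B12-catalysed oxetane ring-opening to alkyl radicals and Co/Ni dual-catalysed aryl–alkyl cross-electrophile coupling. New here: a 2,2-disubstituted oxetane as the alkyl electrophile, primary-C–O regioselectivity, and a tertiary-alcohol product. No stereocentre is formed.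

**Step 7**
- Reactant: 12
- Product: 13 (1-[2-hydroxy-5-(3-hydroxy-3-methylbutyl)-3,6-dimethoxyphenyl]ethan-1-one)
- Conditions: 2 M HCl, THF/MeOH 1:1, 45 °C
- Reagents that add atoms: none
- Why: Acid hydrolysis of the aryl MOM acetal; the tertiary alkyl alcohol is unaffected at this acidity.

**Step 8**
- Reactants: 13, 14 (DMF-DMA)
- Product: 15 ((E)-3-(dimethylamino)-1-[2-hydroxy-5-(3-hydroxy-3-methylbutyl)-3,6-dimethoxyphenyl]prop-2-en-1-one)
- Conditions: DMF-DMA (3 equiv), toluene, 110 °C
- Reagents that add atoms: DMF-DMA, CN(C)C(OC)OC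
- Why: Bredereck-type condensation of the acetyl methyl with the amide acetal gives the enaminone.

**Step 9**
- Reactants: 15, 16 (I2)
- Product: 17 (3-iodo-6-(3-hydroxy-3-methylbutyl)-5,8-dimethoxy-4H-chromen-4-one)
- Conditions: I2 (1.5 equiv), CH2Cl2, rt
- Reagents that add atoms: I2, II
- Why: Gammill-type α-iodination of the enaminone is followed by phenol oxa-conjugate addition and loss of Me2NH, forming the pyranone ring and the 3-iodochromone.

**Step 10**
- Reactants: 18 (resorcinol), 19 (3-methylbut-2-enal)
- Product: 20 (7-hydroxy-2,2-dimethyl-2H-chromene)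
- Conditions: pyridine, 115 °C, 16 h
- Reagents that add atoms: resorcinol Oc1cccc(O)c1; prenal CC(C)=CC=O
- Why: Knoevenagel-type condensation at the ortho carbon, then oxa-6π-electrocyclisation, gives the 2,2-dimethylchromene. The 5-hydroxy regioisomer is a minor product and is separated by chromatography.

**Step 11**
- Reactants: 20, 6 (NIS)
- Product: 21 (6-iodo-7-hydroxy-2,2-dimethyl-2H-chromene)
- Conditions: NIS (1.0 equiv), MeCN, 0 °C, dark
- Reagents that add atoms: NIS, O=C1CCC(=O)N1I
- Why: Electrophilic iodination goes ortho to the OH and para to the ring oxygen at the unhindered C6, not at C8 between the two oxygens.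

**Step 12**
- Reactants: 21, 2 (MOMCl)
- Product: 22 (6-iodo-7-(methoxymethoxy)-2,2-dimethyl-2H-chromene)
- Conditions: MOMCl, DIPEA, CH2Cl2, 0 °C→rt
- Reagents that add atoms: MOMCl, ClCOC
- Why: Phenol MOM protection prevents protodeboronation and catalyst poisoning later.

**Step 13**
- Reactants: 22, 23 (B2pin2)
- Product: 24 (2-[7-(methoxymethoxy)-2,2-dimethyl-2H-chromen-6-yl]-4,4,5,5-tetramethyl-1,3,2-dioxaborolane)
- Conditions: B2pin2, Pd(dppf)Cl2 (5 mol%), KOAc, dioxane, 85 °C
- Reagents that add atoms: B2pin2, CC1(C)OB(OC1(C)C)B1OC(C)(C)C(C)(C)O1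
- Why: Miyaura borylation; the chromene alkene is untouched under these conditions.

**Step 14**
- Reactants: 17, 24
- Product: 25 (6-(3-hydroxy-3-methylbutyl)-5,8-dimethoxy-3-[7-(methoxymethoxy)-2,2-dimethyl-2H-chromen-6-yl]-4H-chromen-4-one)
- Conditions: Pd(PPh3)4 (5 mol%), 2 M aq. Na2CO3, DME, 80 °C
- Reagents that add atoms: none
- Why: Suzuki–Miyaura coupling at the reactive vinyl iodide builds the isoflavone C3–C1' bond; the tertiary OH, MOM, OMe groups and chromene are inert.

**Step 15**
- Reactants: 25, 26 (water)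
- Product: 27 (6-(3-hydroxy-3-methylbutyl)-3-[7-(methoxymethoxy)-2,2-dimethyl-2H-chromen-6-yl]-4H-chromene-4,5,8-trione)
- Conditions: CAN (3 equiv), MeCN/H2O 3:1, 0 °C, 10 min
- Reagents that add atoms: water, O
- Why: Oxidative demethylation of the para-dimethoxyarene (2 Ce(IV)) gives the quinone. The resorcinol-diether B ring is much harder to oxidise.

**Step 16**
- Reactant: 27
- Product: 28 (3-(2-hydroxy-2,2-dimethyl... see list: the 2'-hydroxy quinone)
- Conditions: 1 M HCl, THF, 40 °C
- Reagents that add atoms: none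
- Why: Acid hydrolysis of the B-ring MOM ether. It is done at the stable quinone stage so that the air-sensitive hydroquinone is only made in the last step.

**Step 17**
- Reactant: 28
- Product: 29 (target)
- Conditions: Na2S2O4 (5 equiv), THF/H2O 1:1, rt, N2, 10 min
- Reagents that add atoms: none
- Why: Dithionite reduces the 5,8-quinone to the 5,8-hydroquinone; the 5-OH is chelated to C4=O, and the chromone, chromene and tertiary alcohol are untouched.

## Compound list
1 | 2,5-dimethoxyphenol | COc1ccc(OC)c(O)c1 | starting material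
2 | chloromethyl methyl ether (MOMCl) | ClCOC | starting material
3 | 1-(methoxymethoxy)-2,5-dimethoxybenzene | COCOc1cc(OC)ccc1OC | intermediate
4 | N-methoxy-N-methylacetamide | CC(=O)N(C)OC | starting material
5 | 1-[2-(methoxymethoxy)-3,6-dimethoxyphenyl]ethan-1-one | CC(=O)c1c(OC)ccc(OC)c1OCOC | intermediate
6 | N-iodosuccinimide | O=C1CCC(=O)N1I | starting material
7 | 1-[5-iodo-2-(methoxymethoxy)-3,6-dimethoxyphenyl]ethan-1-one | CC(=O)c1c(OC)c(I)cc(OC)c1OCOC | intermediate
8 | 3-methylbutane-1,3-diol | CC(C)(O)CCO | starting material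
9 | p-toluenesulfonyl chloride | Cc1ccc(S(=O)(=O)Cl)cc1 | starting material
10 | 3-hydroxy-3-methylbutyl tosylate | CC(C)(O)CCOS(=O)(=O)c1ccc(C)cc1 | intermediate
11 | 2,2-dimethyloxetane | CC1(C)CCO1 | intermediate
12 | 1-[5-(3-hydroxy-3-methylbutyl)-2-(methoxymethoxy)-3,6-dimethoxyphenyl]ethan-1-one | CC(=O)c1c(OC)c(CCC(C)(C)O)cc(OC)c1OCOC | intermediate
13 | 1-[2-hydroxy-5-(3-hydroxy-3-methylbutyl)-3,6-dimethoxyphenyl]ethan-1-one | CC(=O)c1c(OC)c(CCC(C)(C)O)cc(OC)c1O | intermediate
14 | N,N-dimethylformamide dimethyl acetal | CN(C)C(OC)OC | starting material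
15 | (E)-3-(dimethylamino)-1-[2-hydroxy-5-(3-hydroxy-3-methylbutyl)-3,6-dimethoxyphenyl]prop-2-en-1-one | CN(C)/C=C/C(=O)c1c(OC)c(CCC(C)(C)O)cc(OC)c1O | intermediate
16 | iodine | II | starting material
17 | 3-iodo-6-(3-hydroxy-3-methylbutyl)-5,8-dimethoxy-4H-chromen-4-one | CC(C)(O)CCc1cc(OC)c2occ(I)c(=O)c2c1OC | intermediate
18 | resorcinol | Oc1cccc(O)c1 | starting material
19 | 3-methylbut-2-enal | CC(C)=CC=O | starting material
20 | 7-hydroxy-2,2-dimethyl-2H-chromene | CC1(C)C=Cc2ccc(O)cc2O1 | intermediate
21 | 6-iodo-7-hydroxy-2,2-dimethyl-2H-chromene | CC1(C)C=Cc2cc(I)c(O)cc2O1 | intermediate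
22 | 6-iodo-7-(methoxymethoxy)-2,2-dimethyl-2H-chromene | CC1(C)C=Cc2cc(I)c(OCOC)cc2O1 | intermediate
23 | bis(pinacolato)diboron | CC1(C)OB(OC1(C)C)B1OC(C)(C)C(C)(C)O1 | starting material
24 | pinacol boronate of 22 (chromen-6-yl-Bpin, 7-OMOM) | CC1(C)C=Cc2cc(B3OC(C)(C)C(C)(C)O3)c(OCOC)cc2O1 | intermediate
25 | 6-(3-hydroxy-3-methylbutyl)-5,8-dimethoxy-3-[7-(methoxymethoxy)-2,2-dimethyl-2H-chromen-6-yl]-4H-chromen-4-one | CC(C)(O)CCc1cc(OC)c2occ(-c3cc4c(cc3OCOC)OC(C)(C)C=C4)c(=O)c2c1OC | intermediate
26 | water | O | starting material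
27 | 5,8-quinone of 25 with B-ring OMOM | CC(C)(O)CCC1=CC(=O)c2occ(-c3cc4c(cc3OCOC)OC(C)(C)C=C4)c(=O)c2C1=O | intermediate
28 | 3-(2-hydroxy-2',2'-dimethylchromenyl) 5,8-quinone, i.e. 3-[7-hydroxy-2,2-dimethyl-2H-chromen-6-yl]-6-(3-hydroxy-3-methylbutyl)chromene-4,5,8-trione | CC(C)(O)CCC1=CC(=O)c2occ(-c3cc4c(cc3O)OC(C)(C)C=C4)c(=O)c2C1=O | intermediate
29 | target | CC(C)(O)CCc1cc(O)c2occ(-c3cc4c(cc3O)OC(C)(C)C=C4)c(=O)c2c1O | target

**Total steps:** 17 (counting the two oxetane steps and four B-ring-fragment steps).
**Longest linear sequence:** 11 steps (1→2→3→6→7→8→9→14→15→16→17).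

## Three steps most likely to fail
1. **Step 6 (proposed new Co/Ni oxetane arylation).** Lewis-acid activation may push C–O cleavage to the tertiary centre, giving elimination rather than coupling. *Fallback (known chemistry):* hydroborate 2-methylbut-3-en-2-ol with 9-BBN and run a B-alkyl Suzuki coupling with aryl iodide 7 (Pd(dppf)Cl2, K3PO4, THF/H2O, 60 °C) to give 12.
2. **Step 15 (CAN oxidation).** CAN may attack the chromene C=C or the electron-rich B ring. *Fallback:* move the unmasking to the chromene-free iodochromone 17. Run CAN, then Na2S2O4 with in-situ bis-MOM protection of the hydroquinone, then the Suzuki coupling, then a final global acid deprotection.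
3. **Step 16 (MOM removal with the acid-sensitive chromene).** Chromene hydration or ring opening may compete. *Fallback:* change the B-ring protecting group to allyl, replacing MOM in 21→22, and remove it with Pd(PPh3)4/PhSiH3 (neutral) at the quinone stage.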